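In a stirred vessel, substrate and coupling partner join reversibly to target and, on a side path, to isomer of the product, while the coupling partner also decomposes on its own.

| setting | Sunday's | Saturday's | Tuesday's | dawn | winter | spring | summer |
|---|---|---|---|---|---|---|---|
| substrate | 41 mM | 57 mM | 90 mM | 41 mM (fed, over 50 min) | 41 mM | 41 mM (fed, over 5.0 min) | 41 mM |
| coupling partner | 73.8 mM | 73.8 mM | 73.8 mM | 73.8 mM | 73.8 mM | 73.8 mM | 73.8 mM (fed, over 50 min) |
| remark | run made earlier | run made earlier | run made earlier | all else is in the flask from the start; the feed brings no volume worth counting | everything together at the start | all else is in the flask from the start; the feed brings no volume worth counting | all else is in the flask from the start; the feed brings no volume worth counting |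
| time |  |  |  | 80 min | 80 min | 80 min | 80 min |

| run | time / min | target / % | substrate / % |
|---|---|---|---|
| Sunday's | 4.00 | 24 | 76 |
| Sunday's | 12.0 | 37 | 58 |
| Sunday's | 20.0 | 36 | 57 |
| Sunday's | 30.0 | 37 | 60 |
| Sunday's | 50.0 | 28 | 65 |
| Saturday's | 5.00 | 25 | 73 |
| Saturday's | 10.0 | 33 | 63 |
| Saturday's | 20.0 | 38 | 60 |
| Saturday's | 30.0 | 33 | 59 |
| Saturday's | 60.0 | 23 | 67 |
| Tuesday's | 5.00 | 24 | 75 |
| Tuesday's | 10.0 | 31 | 68 |
| Tuesday's | 20.0 | 30 | 64 |
| Tuesday's | 30.0 | 31 | 66 |
| Tuesday's | 60.0 | 23 | 75 |

(readings scatter by 1.5 percentage points)

- the flask that comes out highest in amount of target, in percent of the substrate charged, or "all alike" when all lie within 1.5 percentage points (dawn / winter / spring / summer / all alike)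
- target at the end, in percent of the substrate charged, dawn
- target at the end, in percent of the substrate charged, winter
- target at the end, in percent of the substrate charged, spring
- target at the end, in percent of the substrate charged, summer

- the numbers in the tables scatter by 1.5 percentage points (one standard deviation)
- steps thought possible: substrate + coupling partner <-> target; substrate + coupling partner -> isomer of the product; coupling partner -> decomposed reagent

Each molecule of coupling partner thus faces two rates: coupling, which grows with [substrate], and decomposition, which does not. The flasks differ in the ratio of these two, and that ratio can be written with one amount.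

In Sunday's run, [substrate] stops falling at about 20.0 min, with 17.6 mM turned over against 73.8 mM of partner charged, at a mean [substrate] of 32.2 mM. Counting that turnover as the partner's coupled share, [substrate]/([substrate] + X), gives X = 103 mM, the break-even substrate, the [substrate] at which a partner molecule couples as fast as it decomposes, in effect a selectivity factor. Tuesday's run gives 94.3 mM. The count ignores the way back, so this is a reading, good for ranking.

Winter has Sunday's charges, so its ratio is 0.313, and spring, fed in 5.0 min, should sit close by. Dawn's partner waits beside substrate that arrives over 50 min, averaging about 20.5 mM, a ratio of 0.200, lower than winter's. Summer's partner meets substrate nearer its charge, a ratio towards 0.400. So summer should lead and dawn should trail winter.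

The forecast also names summer, at 29%, since “feeding the partner keeps it low early, so less decomposes”, but it sets dawn level with winter and spring, at 23%, 23% and 23%.

The flasks end at 10.8% in dawn, 18.8% in winter, 17.9% in spring and 28.2% in summer.

    substrate + coupling partner ⇌ target (K = 38.0 /M, k = 1.10 /M/min)
    substrate + coupling partner → isomer of the product (k = 0.0840 /M/min)
    coupling partner → decomposed reagent (k = 0.0510 /min)

Mean [substrate] over the first 50 min ran 15.9 mM in dawn, 25.5 mM in winter and 32.9 mM in summer, ratios of 0.154, 0.248 and 0.319 to the break-even substrate. With decomposition struck out, the gap between summer and dawn goes from 17 percentage points to −0.08 points, the largest single effect on it, but the reverse step is a part of that gap too: without the way back it stands at 33 points. A neighbour of summer charged with 100 mM of substrate starts at a ratio of 0.971 and ends with 23.3% of its charge as target, 23.3 mM against 11.5 mM in summer.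

All runs are simulated with made-up constants, and the scatter is random.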